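**Retrosynthetic overview**

1. Iridoid locants are used: C1 acyloxy acetal, O2, C3=C4, C5/C9 ring fusion, C6, C7, C8, C10 on C8, C11 on C4; β is the face of H5 and H9. The strategy rests on the O2-linked pair C1/C3 of the dihydropyran (ring C): both are aldehyde-level carbons, so they are taken as the carbinol carbons of a cis-1,2-diol on a temporary cyclopentane (ring A: C1–C3–C4–C5–C9) whose C1–C3 bond is cut late. C7, the only oxygenated carbon between C6 and C8 of the cyclopentane (ring B), is a ketone carbon supplied by CO.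
2. Endgame: silyl ethers off last; C11 by Vilsmeier formylation and reduction at C4; C1 ester by acylative capture of the enol lactol of the C1,C3-dialdehyde; dialdehyde by periodate scission of the ring A diol.
3. Ring B on the tricyclic enone: (Z)-coumarate at O7 by phosphonoacetate olefination; C7 carbinol by hydroxyl-directed reduction; C5 by hydrogenation; C8 by enolate hydroxylation followed by formaldehyde aldol.
4. Key disconnection: intramolecular Pauson–Khand reaction of a cis-4-propargyl-5-vinyl-dioxolane (C6≡C5–C4–C3–C1–C9=C8) forms C5–C9, C6–C7 and C7–C8; the enyne comes from 2-deoxy-L-ribose in four steps.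
5. Ring order: dioxolane (from the sugar) → rings A and B together (step 5) → ring A cut and ring C closed through O2 (steps 19–20).

Key step: step 5

Remark: lactol 2 is an anomer mixture and the hydroxylation in step 6 may give both C8 epimers; both centres are erased later (steps 2 and 8), so the SMILES leave the anomeric centre open and show the expected major C8 epimer.

**Route**

Step 1
Reactants: 1 2-deoxy-L-ribose
Product: 2 2-deoxy-3,4-O-isopropylidene-L-erythro-pentopyranose (anomer mixture)
Conditions: 2-methoxypropene, pyridinium p-toluenesulfonate (cat.), EtOAc, 0 °C → rt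
Reagents that add atoms: 2-methoxypropene, COC(C)=C
Why: Acid-catalysed acetonide formation (transketalisation) takes the only cis-vicinal diol of the pyranose, O3/O4, and leaves the lactol carbon free for homologation, with no stereocentre touched.

Step 2
Reactants: 2 2-deoxy-3,4-O-isopropylidene-L-erythro-pentopyranose
Product: 3 [(4S,5R)-2,2-dimethyl-5-(prop-2-yn-1-yl)-1,3-dioxolan-4-yl]methanol
Conditions: dimethyl (1-diazo-2-oxopropyl)phosphonate, K2CO3, MeOH, 0 °C → rt
Reagents that add atoms: dimethyl (1-diazo-2-oxopropyl)phosphonate, CC(=O)C(=[N+]=[N-])P(=O)(OC)OC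
Why: Seyferth–Gilbert homologation in the Ohira–Bestmann form converts the open-chain aldehyde in equilibrium with the lactol into the terminal alkyne (new carbon C6, former lactol carbon C5) and frees the primary alcohol, the dioxolane stereocentres not being involved.

Step 3
Reactants: 3 [(4S,5R)-2,2-dimethyl-5-(prop-2-yn-1-yl)-1,3-dioxolan-4-yl]methanol
Product: 4 (4R,5R)-2,2-dimethyl-5-(prop-2-yn-1-yl)-1,3-dioxolane-4-carbaldehyde
Conditions: Dess–Martin periodinane, CH2Cl2, 0 °C → rt; used crude
Reagents that add atoms: none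
Why: Dess–Martin oxidation of the primary alcohol under non-basic conditions is chosen so that the cis α-alkoxy aldehyde should not epimerise.

Step 4
Reactants: 4 (4R,5R)-2,2-dimethyl-5-(prop-2-yn-1-yl)-1,3-dioxolane-4-carbaldehyde
Product: 5 (4R,5S)-2,2-dimethyl-4-(prop-2-yn-1-yl)-5-vinyl-1,3-dioxolane (cis)
Conditions: Ph3PCH3Br, KN(SiMe3)2, THF, 0 °C; then 4, −78 °C → rt
Reagents that add atoms: methyltriphenylphosphonium bromide, C[P+](c1ccccc1)(c1ccccc1)c1ccccc1.[Br-]
Why: Wittig methylenation with the phosphonium salt in slight excess over base (no free amide to deprotonate the alkyne or epimerise the aldehyde) gives the vinyl group C9=C8 with the cis-dioxolane intact.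

Step 5
Reactants: 5 (4R,5S)-2,2-dimethyl-4-(prop-2-yn-1-yl)-5-vinyl-1,3-dioxolane
Product: 7 tricyclic enone (ring A acetonide with O1 and O3 β; C7 ketone; C5=C6; H9 β), via hexacarbonyldicobalt alkyne complex 6 (not isolated)
Conditions: Co2(CO)8 (1.1 equiv), CH2Cl2, rt; then N-methylmorpholine N-oxide (6 equiv), 0 °C → rt
Reagents that add atoms: dicobalt octacarbonyl Co2(CO)8 (one CO becomes C7=O), [Co].[Co].[C-]#[O+].[C-]#[O+].[C-]#[O+].[C-]#[O+].[C-]#[O+].[C-]#[O+].[C-]#[O+].[C-]#[O+]
Why: The terminal alkyne binds Co2(CO)6 to give 6; N-oxide-induced loss of one CO as CO2 opens a site for the vinyl group, which inserts at the internal alkyne carbon to form C5–C9, and CO insertion with reductive elimination forms C7–C8 and C6–C7 (intramolecular Pauson–Khand [2+2+1] cyclocarbonylation of a sugar-derived 1,6-enyne, a known reaction type). Ring A (C1–C3–C4–C5–C9) closes in the 5-exo mode at both the alkene and the alkyne during the insertion, and ring B (C5–C6–C7–C8–C9) closes by the final reductive elimination at cobalt. The only new stereocentre, C9, is controlled by the dioxolane stereocentres C1 and C3: in the cobaltacycle-forming transition state the cis-fused dioxolane takes the convex face, so H9 ends syn to O1 and O3 and ring B anti to the acetonide (cis-anti-cis tricycle). The step therefore needs facial selectivity in the alkene insertion (regiochemistry is fixed by the tether), and this is secured by the rigid cis-dioxolane, which also removes two rotors and holds both arms on one face so that cyclisation should outrun decomplexation. The absolute configuration at C9 follows from the L-sugar.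

Step 6
Reactants: 7 tricyclic enone
Product: 8 8-hydroxy enone (8-OH mainly β)
Conditions: KN(SiMe3)2, THF, −78 °C; then 2-(benzenesulfonyl)-3-phenyloxaziridine, −78 °C; aq. NH4Cl
Reagents that add atoms: 2-(benzenesulfonyl)-3-phenyloxaziridine, O=S(=O)(c1ccccc1)N1OC1c1ccccc1
Why: Kinetic α′-deprotonation at C8 gives the cross-conjugated enolate (γ-deprotonation, which could expel a dioxolane oxygen, is avoided at low temperature) and oxygen transfer from the N-sulfonyloxaziridine (Davis enolate hydroxylation) occurs anti to the C9–C1 bond, the C8 configuration being erased in step 8.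

Step 7
Reactants: 8 8-hydroxy enone
Product: 9 8-O-benzyl enone
Conditions: 2-benzyloxy-1-methylpyridinium triflate, MgO, PhCF3, 83 °C
Reagents that add atoms: 2-benzyloxy-1-methylpyridinium trifluoromethanesulfonate, C[n+]1ccccc1OCc1ccccc1.[O-]S(=O)(=O)C(F)(F)F
Why: O-Benzylation by thermal benzyl transfer from the pyridinium salt under near-neutral conditions suits an α-ketol that tolerates neither alkoxide formation nor strong acid (acetonide), and a benzyl ether cannot migrate between oxygens in the enolate of step 8.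

Step 8
Reactants: 9 8-O-benzyl enone
Product: 10 8α-benzyloxy-8β-(hydroxymethyl) enone
Conditions: LiN(iPr)2, THF, −78 °C; then monomeric CH2O in THF (from cracked paraformaldehyde), −78 °C; AcOH quench
Reagents that add atoms: formaldehyde, C=O
Why: Aldol addition of the fully substituted α-benzyloxy lithium enolate to formaldehyde creates the C8 quaternary centre, and because the electrophile approaches the planar enolate from the β face, anti to the C9–C1 bond of ring A, C10 is β and the oxygen introduced earlier is left α.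

Step 9
Reactants: 10 8α-benzyloxy-8β-(hydroxymethyl) enone
Product: 11 saturated keto diol (C7 ketone; 8α-OH; 8β-CH2OH; H5 and H9 β)
Conditions: H2 (1 atm), 10% Pd/C, EtOAc–EtOH, rt
Reagents that add atoms: none
Why: Catalytic hydrogenation adds hydrogen to C5 and C6 from the β face because only the cis-fused bicyclo[3.3.0] junction is attainable without severe strain (the β-CH2OH can assist adsorption), which sets H5 cis to H9, and the same catalyst hydrogenolyses the benzyl ether to free the tertiary 8α-hydroxyl.

Step 10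
Reactants: 11 saturated keto diol
Product: 12 10-O-tert-butyldiphenylsilyl hydroxy ketone
Conditions: t-BuPh2SiCl, imidazole, DMF, 0 °C → rt
Reagents that add atoms: tert-butyl(chloro)diphenylsilane, CC(C)(C)[Si](Cl)(c1ccccc1)c1ccccc1
Why: Silylation with a bulky chlorosilane is selective for the primary C10 hydroxyl over the tertiary C8 hydroxyl, which removes the β-hydroxyl as a competing directing group and installs an acid-stable ether.

Step 11
Reactants: 12 10-O-tert-butyldiphenylsilyl hydroxy ketone
Product: 13 7β,8α-diol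
Conditions: Me4NBH(OAc)3, MeCN–AcOH (1:1), −30 → 0 °C
Reagents that add atoms: none
Why: Hydroxyl-directed reduction of the Evans–Saksena type: the triacetoxyborohydride, unreactive toward the unactivated ketone, exchanges an acetate for the 8α-hydroxyl and delivers hydride intramolecularly to the α face of C7, so that 7-OH is β and trans to 8-OH.

Step 12
Reactants: 14 diphenyl phosphite (diphenyl phosphonate), 15 tert-butyl bromoacetate
Product: 16 tert-butyl 2-(diphenoxyphosphoryl)acetate
Conditions: Et3N, CH2Cl2, 0 °C → rt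
Reagents that add atoms: none
Why: Michaelis–Becker-type P-alkylation of the acidic diaryl H-phosphonate by the α-bromo ester under amine base is the usual access to diaryl phosphonoacetates.

Step 13
Reactants: 16 tert-butyl 2-(diphenoxyphosphoryl)acetate
Product: 17 2-(diphenoxyphosphoryl)acetic acid
Conditions: CF3CO2H, CH2Cl2, 0 °C → rt
Reagents that add atoms: none
Why: Acidolysis of the tert-butyl ester with loss of 2-methylpropene leaves untouched the aryl phosphonate esters, which would not survive hydroxide.

Step 14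
Reactants: 13 7β,8α-diol, 17 2-(diphenoxyphosphoryl)acetic acid
Product: 18 7-O-[(diphenoxyphosphoryl)acetyl] ester of 13
Conditions: DCC, DMAP (cat.), CH2Cl2, 0 °C → rt
Reagents that add atoms: none
Why: Steglich esterification acylates only the secondary 7β-hydroxyl, the tertiary 8α-hydroxyl being unreactive, and retains the C7 configuration.

Step 15
Reactants: 19 4-hydroxybenzaldehyde
Product: 20 4-[(tert-butyldimethylsilyl)oxy]benzaldehyde
Conditions: t-BuMe2SiCl, imidazole, CH2Cl2, rt
Reagents that add atoms: tert-butyl(chloro)dimethylsilane, CC(C)(C)[Si](C)(C)Cl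
Why: Silylation of the phenol masks the acidic hydroxyl for the olefination and gives an ether that fluoride removes in the last step.

Step 16
Reactants: 18 7-O-[(diphenoxyphosphoryl)acetyl] ester, 20 4-[(tert-butyldimethylsilyl)oxy]benzaldehyde
Product: 21 7-O-[(Z)-3-(4-tert-butyldimethylsilyloxyphenyl)prop-2-enoyl] ester (ring A acetonide; free 8α-OH)
Conditions: NaH (1.0 equiv), THF, 0 °C; then 20, −78 → −20 °C; light excluded from here on
Reagents that add atoms: none
Why: Z-selective Horner–Wadsworth–Emmons olefination with a diaryl phosphonoacetate: the electron-poor aryloxy groups make elimination from the kinetically formed syn adduct faster than its reversal, so the aromatic aldehyde should give the (Z)-cinnamate, and the phosphonate is deprotonated in preference to the tertiary alcohol.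

Step 17
Reactants: 21 7-O-(Z)-coumaroyl acetonide
Product: 22 ring A 1,3-diol (1,3,8-triol)
Conditions: AcOH–H2O (4:1), 50 °C
Reagents that add atoms: none
Why: Acid hydrolysis of the isopropylidene acetal releases the sacrificial C1/C3 cis-diol at a stage where every other group (aryl and diphenylsilyl ethers, esters, the Z-enoate) tolerates aqueous acetic acid.

Step 18
Reactants: 22 ring A 1,3-diol
Product: 24 8-O-triethylsilyl ring A phenylboronate, via ring A phenylboronate 23 (not isolated)
Conditions: PhB(OH)2, MgSO4, CH2Cl2, rt; filter; then 2,6-lutidine, Et3SiOSO2CF3, −78 → 0 °C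
Reagents that add atoms: phenylboronic acid, OB(O)c1ccccc1; triethylsilyl trifluoromethanesulfonate, CC[Si](CC)(CC)OS(=O)(=O)C(F)(F)F
Why: Cyclic boronate formation is specific for the cis-vicinal diol on ring A, so the silyl triflate can only silylate the tertiary 8α-hydroxyl, which must be capped because it lies on the α face and would add to C3 once the aldehydes are unveiled.

Step 19
Reactants: 24 8-O-triethylsilyl ring A phenylboronate
Product: 26 C1/C3 dialdehyde, via 8-O-triethylsilyl ring A diol 25 (not isolated)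
Conditions: NaIO4, THF–pH 7 phosphate buffer, 0 °C → rt; used directly
Reagents that add atoms: none
Why: Malaprade glycol cleavage: the boronate hydrolyses reversibly in the buffered aqueous medium and periodate consumes the liberated cis-diol through its cyclic periodate ester, cutting C1–C3 under neutral conditions that should leave C9 (α to the new C1 aldehyde) unepimerised.

Step 20
Reactants: 26 C1/C3 dialdehyde, 27 (R)-3-methylpentanoic acid
Product: 30 1β-O-[(R)-3-methylpentanoyl] enol ether acetal lacking C11, via (R)-3-methylpentanoyl chloride 28 (not isolated), via enol lactol 29 (not isolated)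
Conditions: 27, (COCl)2, DMF (cat.), CH2Cl2, 0 °C → rt, concentrate; then 26, pyridine, DMAP, CH2Cl2, 0 °C → rt
Reagents that add atoms: none
Why: Under base the 1,5-dialdehyde equilibrates with its cyclic enol hemiacetal (only the C3 aldehyde has an unhindered α-CH2, so its enol oxygen becomes O2 and closes ring C on C1), and DMAP-catalysed O-acylation of the lactol hydroxyl traps this tautomer as the acyloxy acetal with the ester β, trans to the C9–C8 bond, for steric and anomeric reasons.

Step 21
Reactants: 30 1β-O-acyl enol ether acetal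
Product: 31 4-formyl enol ether
Conditions: POCl3, DMF, 0 °C → rt; then aq. NaOAc, 0 °C
Reagents that add atoms: N,N-dimethylformamide, CN(C)C=O; water, O
Why: Vilsmeier–Haack formylation: the chloroiminium ion is attacked by C4, the nucleophilic β-carbon of the enol ether, loss of H4 restores C3=C4 and hydrolysis of the vinylogous amidinium salt gives the C11 aldehyde, a reaction known for dihydropyran enol ethers bearing an anomeric ester.

Step 22
Reactants: 31 4-formyl enol ether
Product: 32 C11 alcohol
Conditions: NaBH4, THF–EtOH, −20 → 0 °C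
Reagents that add atoms: none
Why: Borohydride 1,2-reduction of the β-alkoxy enal is much faster at low temperature than attack on the cinnamate or the anomeric ester and gives the C11 allylic alcohol.

Step 23
Reactants: 32 C11 alcohol
Product: 33 CNP0217341.1 (target)
Conditions: Bu4NF, AcOH (1:1), THF, 0 °C → rt, dark
Reagents that add atoms: none
Why: Fluoride-induced desilylation removes the aryl, tertiary triethylsilyl and primary tert-butyldiphenylsilyl ethers, buffered with acetic acid so that no free alkoxide triggers O7→O10 acyl migration or anomeric ester loss and no strong acid triggers addition of 8-OH to the enol ether.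

**Compound list**

1 | 2-deoxy-L-ribose | O=CC[C@@H](O)[C@@H](O)CO | starting material
2 | 2-deoxy-3,4-O-isopropylidene-L-erythro-pentopyranose (anomer mixture) | OC1C[C@H]2OC(C)(C)O[C@H]2CO1 | intermediate
3 | [(4S,5R)-2,2-dimethyl-5-(prop-2-yn-1-yl)-1,3-dioxolan-4-yl]methanol | C#CC[C@H]1OC(C)(C)O[C@H]1CO | intermediate
4 | (4R,5R)-2,2-dimethyl-5-(prop-2-yn-1-yl)-1,3-dioxolane-4-carbaldehyde | C#CC[C@H]1OC(C)(C)O[C@H]1C=O | intermediate
5 | (4R,5S)-2,2-dimethyl-4-(prop-2-yn-1-yl)-5-vinyl-1,3-dioxolane | C#CC[C@H]1OC(C)(C)O[C@H]1C=C | intermediate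
6 | hexacarbonyldicobalt complex of the alkyne of 5 | [CH]12[Co]3(=C=O)(=C=O)(=C=O)[Co]1(=C=O)(=C=O)(=C=O)C23C[C@H]4OC(C)(C)O[C@H]4C=C | intermediate
7 | tricyclic enone: ring A acetonide (O1, O3 β), C7 ketone, C5=C6, H9 β | O=C1C=C2C[C@H]3OC(C)(C)O[C@H]3[C@@H]2C1 | intermediate
8 | 8β-hydroxy derivative of 7 | CC1(C)O[C@@H]2CC3=CC(=O)[C@H](O)[C@H]3[C@@H]2O1 | intermediate
9 | 8β-benzyloxy derivative of 7 | CC1(C)O[C@@H]2CC3=CC(=O)[C@H](OCc4ccccc4)[C@H]3[C@@H]2O1 | intermediate
10 | 8α-benzyloxy-8β-(hydroxymethyl) enone | CC1(C)O[C@@H]2CC3=CC(=O)[C@](OCc4ccccc4)(CO)[C@H]3[C@@H]2O1 | intermediate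
11 | saturated keto diol: C7 ketone, 8α-OH, 8β-CH2OH, H5 and H9 β, ring A acetonide | CC1(C)O[C@@H]2C[C@H]3CC(=O)[C@](O)(CO)[C@H]3[C@@H]2O1 | intermediate
12 | 10-O-tert-butyldiphenylsilyl ether of 11 | CC1(C)O[C@@H]2C[C@H]3CC(=O)[C@](O)(CO[Si](c4ccccc4)(c4ccccc4)C(C)(C)C)[C@H]3[C@@H]2O1 | intermediate
13 | 7β,8α-diol (10-O-silyl, ring A acetonide) | CC1(C)O[C@@H]2C[C@H]3C[C@H](O)[C@](O)(CO[Si](c4ccccc4)(c4ccccc4)C(C)(C)C)[C@H]3[C@@H]2O1 | intermediate
14 | diphenyl phosphite | O=[PH](Oc1ccccc1)Oc1ccccc1 | starting material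
15 | tert-butyl bromoacetate | CC(C)(C)OC(=O)CBr | starting material
16 | tert-butyl 2-(diphenoxyphosphoryl)acetate | CC(C)(C)OC(=O)CP(=O)(Oc1ccccc1)Oc1ccccc1 | intermediate
17 | 2-(diphenoxyphosphoryl)acetic acid | OC(=O)CP(=O)(Oc1ccccc1)Oc1ccccc1 | intermediate
18 | 7-O-[(diphenoxyphosphoryl)acetyl] ester of 13 | CC1(C)O[C@@H]2C[C@H]3C[C@H](OC(=O)CP(=O)(Oc4ccccc4)Oc4ccccc4)[C@](O)(CO[Si](c4ccccc4)(c4ccccc4)C(C)(C)C)[C@H]3[C@@H]2O1 | intermediate
19 | 4-hydroxybenzaldehyde | O=Cc1ccc(O)cc1 | starting material
20 | 4-[(tert-butyldimethylsilyl)oxy]benzaldehyde | O=Cc1ccc(O[Si](C)(C)C(C)(C)C)cc1 | intermediate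
21 | 7-O-[(Z)-3-(4-tert-butyldimethylsilyloxyphenyl)prop-2-enoyl] ester of 13 | CC1(C)O[C@@H]2C[C@H]3C[C@H](OC(=O)/C=C\c4ccc(O[Si](C)(C)C(C)(C)C)cc4)[C@](O)(CO[Si](c4ccccc4)(c4ccccc4)C(C)(C)C)[C@H]3[C@@H]2O1 | intermediate
22 | ring A 1,3-diol from 21 (1,3,8-triol; O1, O3 β) | O[C@@H]1C[C@H]2C[C@H](OC(=O)/C=C\c3ccc(O[Si](C)(C)C(C)(C)C)cc3)[C@](O)(CO[Si](c3ccccc3)(c3ccccc3)C(C)(C)C)[C@H]2[C@@H]1O | intermediate
23 | 1,3-O-phenylboronate of 22 | c1ccccc1B1O[C@@H]2C[C@H]3C[C@H](OC(=O)/C=C\c4ccc(O[Si](C)(C)C(C)(C)C)cc4)[C@](O)(CO[Si](c4ccccc4)(c4ccccc4)C(C)(C)C)[C@H]3[C@@H]2O1 | intermediate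
24 | 8-O-triethylsilyl ether of 23 | c1ccccc1B1O[C@@H]2C[C@H]3C[C@H](OC(=O)/C=C\c4ccc(O[Si](C)(C)C(C)(C)C)cc4)[C@](O[Si](CC)(CC)CC)(CO[Si](c4ccccc4)(c4ccccc4)C(C)(C)C)[C@H]3[C@@H]2O1 | intermediate
25 | 8-O-triethylsilyl ring A 1,3-diol | O[C@@H]1C[C@H]2C[C@H](OC(=O)/C=C\c3ccc(O[Si](C)(C)C(C)(C)C)cc3)[C@](O[Si](CC)(CC)CC)(CO[Si](c3ccccc3)(c3ccccc3)C(C)(C)C)[C@H]2[C@@H]1O | intermediate
26 | C1/C3 dialdehyde (C9–CHO and C5–CH2–CHO on ring B; H5, H9 β) | O=CC[C@H]1C[C@H](OC(=O)/C=C\c2ccc(O[Si](C)(C)C(C)(C)C)cc2)[C@](O[Si](CC)(CC)CC)(CO[Si](c2ccccc2)(c2ccccc2)C(C)(C)C)[C@H]1C=O | intermediate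
27 | (R)-3-methylpentanoic acid | CC[C@@H](C)CC(=O)O | starting material
28 | (R)-3-methylpentanoyl chloride | CC[C@@H](C)CC(=O)Cl | intermediate
29 | enol lactol (1β-OH, C3=C4, no C11) | O[C@@H]1OC=C[C@H]2C[C@H](OC(=O)/C=C\c3ccc(O[Si](C)(C)C(C)(C)C)cc3)[C@](O[Si](CC)(CC)CC)(CO[Si](c3ccccc3)(c3ccccc3)C(C)(C)C)[C@@H]12 | intermediate
30 | 1β-O-[(R)-3-methylpentanoyl] ester of 29 | CC[C@@H](C)CC(=O)O[C@@H]1OC=C[C@H]2C[C@H](OC(=O)/C=C\c3ccc(O[Si](C)(C)C(C)(C)C)cc3)[C@](O[Si](CC)(CC)CC)(CO[Si](c3ccccc3)(c3ccccc3)C(C)(C)C)[C@@H]12 | intermediate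
31 | 4-formyl derivative of 30 (C11 aldehyde) | CC[C@@H](C)CC(=O)O[C@@H]1OC=C(C=O)[C@H]2C[C@H](OC(=O)/C=C\c3ccc(O[Si](C)(C)C(C)(C)C)cc3)[C@](O[Si](CC)(CC)CC)(CO[Si](c3ccccc3)(c3ccccc3)C(C)(C)C)[C@@H]12 | intermediate
32 | C11 alcohol (tris-silyl ether of the target) | CC[C@@H](C)CC(=O)O[C@@H]1OC=C(CO)[C@H]2C[C@H](OC(=O)/C=C\c3ccc(O[Si](C)(C)C(C)(C)C)cc3)[C@](O[Si](CC)(CC)CC)(CO[Si](c3ccccc3)(c3ccccc3)C(C)(C)C)[C@@H]12 | intermediate
33 | CNP0217341.1 | CC[C@@H](C)CC(=O)O[C@@H]1OC=C(CO)[C@H]2C[C@H](OC(=O)/C=C\c3ccc(O)cc3)[C@](O)(CO)[C@@H]12 | target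

**Step count and risk**

Total step count: 23. Longest linear sequence: 20 steps (1–11, 14, 16–23).

Steps most likely to fail:

- **Step 5.** The alkene insertion may discriminate poorly between the two faces (H9 anti instead of syn to the dioxolane oxygens), or the complex may lose cobalt before cyclising. The fallback sets out from 5 and reshapes the precursor. Deprotonation with n-BuLi and quenching with Me3SiCl gives the C6-trimethylsilyl enyne F1. Co2(CO)8 converts it into its hexacarbonyldicobalt complex F2, which with N-methylmorpholine N-oxide closes to the 6-trimethylsilyl enone F3; the bulky alkyne terminus should enlarge the steric difference between the two cobaltacycle transition states. Bu4NF in wet THF at 0 °C removes silicon from the α-silyl enone and returns to 7.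

- **Step 11.** The hindered tertiary hydroxyl may exchange onto boron too slowly, or hydride may arrive from the open β face and give the 7α-alcohol. The fallback sets out from 12 and replaces directed delivery by inversion. NaBH4 in MeOH at −40 °C, attacking the convex β face, should give the 7α,8α-cis-diol F4. Mitsunobu esterification of F4 with acid 17 (PPh3, DIAD, toluene, 0 °C → rt) reacts only at the secondary carbinol, inverts C7 and comes back to the route at 18.

- **Step 20.** Tautomerisation of the dialdehyde to the enol lactol may be slow, so that enol ester formation at C3, aldol oligomerisation or epimerisation at C9 compete with capture. The fallback sets out from 26 and dehydrates in a separate operation. Stirring in THF–H2O gives the cyclic bis-hemiacetal F5. MeSO2Cl (1.05 equiv) and Et3N at −40 → 0 °C sulfonylate the less hindered C3 hydroxyl to the 3-O-methanesulfonate F6, which loses methanesulfonate together with H4, as in the conversion of 2-deoxy lactols into glycals. This gives enol lactol 29, now isolated, and carbodiimide esterification of 29 with acid 27 (DCC, DMAP, CH2Cl2) comes back to the route at 30.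

**Further compounds**

F1 | step 5 | (4R,5S)-2,2-dimethyl-4-[3-(trimethylsilyl)prop-2-yn-1-yl]-5-vinyl-1,3-dioxolane | C[Si](C)(C)C#CC[C@H]1OC(C)(C)O[C@H]1C=C
F2 | step 5 | hexacarbonyldicobalt complex of the alkyne of F1 | C[Si](C)(C)C12[Co]3(=C=O)(=C=O)(=C=O)[Co]1(=C=O)(=C=O)(=C=O)C23C[C@H]4OC(C)(C)O[C@H]4C=C
F3 | step 5 | 6-trimethylsilyl derivative of enone 7 | O=C1C([Si](C)(C)C)=C2C[C@H]3OC(C)(C)O[C@H]3[C@@H]2C1
F4 | step 11 | 7α,8α-diol (C7 epimer of 13) | CC1(C)O[C@@H]2C[C@H]3C[C@@H](O)[C@](O)(CO[Si](c4ccccc4)(c4ccccc4)C(C)(C)C)[C@H]3[C@@H]2O1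
F5 | step 20 | cyclic bis-hemiacetal of 26 (1,3-dihydroxy tetrahydropyran, anomer mixtures at C1 and C3) | OC1OC(O)C[C@H]2C[C@H](OC(=O)/C=C\c3ccc(O[Si](C)(C)C(C)(C)C)cc3)[C@](O[Si](CC)(CC)CC)(CO[Si](c3ccccc3)(c3ccccc3)C(C)(C)C)[C@@H]12
F6 | step 20 | 3-O-methanesulfonate of F5 | OC1OC(OS(C)(=O)=O)C[C@H]2C[C@H](OC(=O)/C=C\c3ccc(O[Si](C)(C)C(C)(C)C)cc3)[C@](O[Si](CC)(CC)CC)(CO[Si](c3ccccc3)(c3ccccc3)C(C)(C)C)[C@@H]12
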